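The route rests on breaking the C1'–C6' bond of the cyclohexene ring in the C6 side chain, which turns that ring back into an achiral (E)-geranyl chain on a phloroglucinol core. One operation then does the stereochemical work: a chiral BINOL-derived acid activated by SnCl4 protonates the terminal alkene, closes the six-membered ring, sets the only stereocentre (C1') and leaves the C2'=C3' alkene. The step exploits the fact that C1', the gem-dimethyl carbon C6' and the ring alkene form the exact pattern of a geranyl cation–olefin cyclization. The precursor is 2-geranylphloroglucinol with both flanking oxygens as pivalates and the para oxygen, the future O1 of ring C, as a TIPS ether.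

Key step: step 6

Locants: flavonol numbering for the core; primed locants for the cyclohexene ring (C1' bears the benzylic CH2, C2'=C3' is the alkene, C6' is the gem-dimethyl carbon); the geranyl chain is numbered C1–C8 from the benzylic carbon.

Assumption (sense of induction): with related polyprenoid substrates the (R)-configured BINOL·SnCl4 acids are recalled to give the normal terpenoid series (5α-H type), which maps onto (S) at C1' here. The (S)-ligand is therefore specified, and the mirror-image ligand would be taken if the sense proved opposite on this substrate.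

Remark on protecting groups: after the cyclization the two ring-A oxygens and the ring-B oxygen are carried as allyl ethers, so that the last step needs no acid next to the C2'=C3' alkene.

**Step 1**
Reactants: 1 phloroglucinol
Product: 2 5-[(triisopropylsilyl)oxy]benzene-1,3-diol
Conditions: TIPSCl (1.0 equiv), imidazole (2.2 equiv), DMF, 0 °C → rt
Reagents that add atoms: triisopropylsilyl chloride, CC(C)[Si](Cl)(C(C)C)C(C)C
Why: Imidazole-mediated O-silylation of a symmetric triphenol with one equivalent of a bulky silyl chloride should stop mainly at the mono-ether, and unreacted 1 and the bis-ether are easily separated.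

**Step 2**
Reactants: 2 5-[(triisopropylsilyl)oxy]benzene-1,3-diol
Product: 3 [3,5-bis(methoxymethoxy)phenoxy]triisopropylsilane
Conditions: MOMCl (3.0 equiv), i-Pr2NEt (4.0 equiv), CH2Cl2, 0 °C → rt
Reagents that add atoms: chloromethyl methyl ether, COCCl
Why: Williamson-type O-alkylation of both phenols under amine base forms the two acetal ethers and leaves the aryl silyl ether untouched.

**Step 3**
Reactants: 3 [3,5-bis(methoxymethoxy)phenoxy]triisopropylsilane; 4 geranyl bromide
Product: 7 {4-[(2E)-3,7-dimethylocta-2,6-dien-1-yl]-3,5-bis(methoxymethoxy)phenoxy}triisopropylsilane, via aryllithium 5 (not isolated), via arylcopper 6 (not isolated)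
Conditions: n-BuLi (1.2 equiv), THF, 0 °C; CuBr·SMe2 (1.2 equiv), –78 → –40 °C; 4 (1.3 equiv), –78 °C → rt
Reagents that add atoms: none
Why: Directed ortho-metalation occurs at the only carbon flanked by two MOM ethers (the bulky OTIPS shields its own neighbours), and after transmetalation the organocopper displaces the primary allylic bromide in the SN2 sense, which keeps the E geometry of C2=C3.

**Step 4**
Reactants: 7 {4-[(2E)-3,7-dimethylocta-2,6-dien-1-yl]-3,5-bis(methoxymethoxy)phenoxy}triisopropylsilane
Product: 8 2-[(2E)-3,7-dimethylocta-2,6-dien-1-yl]-5-(triisopropylsilyloxy)benzene-1,3-diol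
Conditions: p-TsOH·H2O (0.3 equiv), MeOH, 25–40 °C
Reagents that add atoms: none
Why: Acid-catalysed acetal methanolysis removes aryl MOM ethers at an acid strength at which the aryl TIPS ether and the two trisubstituted alkenes should remain intact.

**Step 5**
Reactants: 8 2-[(2E)-3,7-dimethylocta-2,6-dien-1-yl]-5-(triisopropylsilyloxy)benzene-1,3-diol
Product: 9 2-[(2E)-3,7-dimethylocta-2,6-dien-1-yl]-5-(triisopropylsilyloxy)-1,3-phenylene bis(2,2-dimethylpropanoate)
Conditions: PivCl (3.0 equiv), Et3N (4.0 equiv), DMAP (0.1 equiv), CH2Cl2, 0 °C → rt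
Reagents that add atoms: pivaloyl chloride, CC(C)(C)C(=O)Cl
Why: DMAP-catalysed nucleophilic acyl substitution converts both phenols into hindered, electron-poor esters that cannot act as oxygen nucleophiles in the next step.

**Step 6**
Reactants: 9 2-[(2E)-3,7-dimethylocta-2,6-dien-1-yl]-5-(triisopropylsilyloxy)-1,3-phenylene bis(2,2-dimethylpropanoate)
Product: 10 2-{[(1R)-2,6,6-trimethylcyclohex-2-en-1-yl]methyl}-5-(triisopropylsilyloxy)-1,3-phenylene bis(2,2-dimethylpropanoate)
Conditions: (S)-2-(2-fluorobenzyloxy)-2'-hydroxy-1,1'-binaphthyl (2.2 equiv), SnCl4 (2.0 equiv), toluene, –78 °C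
Reagents that add atoms: none
Why: The SnCl4-bound binaphthol is a strong chiral Brønsted acid that places its proton on C6 of the geranyl chain while the C2=C3 alkene attacks C7 through a chair-like arrangement, so that protonation and formation of the C1'–C6' bond are concerted; the tertiary cation left at C2' then loses the pseudoaxial C3' proton to the tin-bound aryloxide. The closest known reaction type is the enantioselective proton-initiated cyclization of geranyl- and homogeranyl-arenes by BINOL·SnCl4 acids. The cyclohexene closes 6-endo-trig with respect to the attacking C2=C3 alkene (Markovnikov attack through its CH terminus). C1' is controlled by the reagent: the chiral acid selects the enantioface of the terminal alkene and the chair relays this to the face of C2=C3 that bonds to C6', the (S)-ligand being chosen for the (R) centre. The step needs elimination instead of trapping and C3'–H loss instead of methyl or C1'–H loss; the two pivalates make the flanking oxygens non-nucleophilic and occupy both ortho carbons, so neither hexahydroxanthene formation nor Friedel–Crafts closure can end the reaction, and kinetic deprotonation at –78 °C favours the ring CH2 whose C–H bond is aligned with the empty orbital.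

**Step 7**
Reactants: 10 2-{[(1R)-2,6,6-trimethylcyclohex-2-en-1-yl]methyl}-5-(triisopropylsilyloxy)-1,3-phenylene bis(2,2-dimethylpropanoate)
Product: 11 2-{[(1R)-2,6,6-trimethylcyclohex-2-en-1-yl]methyl}-5-(triisopropylsilyloxy)benzene-1,3-diol
Conditions: i-Bu2AlH (5 equiv), CH2Cl2, –78 °C
Reagents that add atoms: none
Why: Reductive ester cleavage by hydride releases both phenols at low temperature, where neither the aryl silyl ether nor the ring alkene reacts.

**Step 8**
Reactants: 11 2-{[(1R)-2,6,6-trimethylcyclohex-2-en-1-yl]methyl}-5-(triisopropylsilyloxy)benzene-1,3-diol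
Product: 12 {3,5-bis(allyloxy)-4-{[(1R)-2,6,6-trimethylcyclohex-2-en-1-yl]methyl}phenoxy}triisopropylsilane
Conditions: allyl bromide (3 equiv), K2CO3 (4 equiv), acetone, 50 °C
Reagents that add atoms: allyl bromide, C=CCBr
Why: Williamson ether synthesis under mild carbonate base should give O-allylation of both phenols, and allyl ethers withstand the basic and oxidative steps ahead while being removable without acid.

**Step 9**
Reactants: 12 {3,5-bis(allyloxy)-4-{[(1R)-2,6,6-trimethylcyclohex-2-en-1-yl]methyl}phenoxy}triisopropylsilane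
Product: 13 3,5-bis(allyloxy)-4-{[(1R)-2,6,6-trimethylcyclohex-2-en-1-yl]methyl}phenol
Conditions: Bu4NF (1.1 equiv), THF, 0 °C
Reagents that add atoms: none
Why: Fluoride-induced desilylation frees only the phenol para to the side chain, the oxygen that becomes O1 of ring C.

**Step 10**
Reactants: 13 3,5-bis(allyloxy)-4-{[(1R)-2,6,6-trimethylcyclohex-2-en-1-yl]methyl}phenol
Product: 15 2,4-bis(allyloxy)-6-hydroxy-3-{[(1R)-2,6,6-trimethylcyclohex-2-en-1-yl]methyl}benzaldehyde, via hydroxymethylphenol 14 (not isolated)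
Conditions: MgCl2 (2 equiv), Et3N (4 equiv), (CH2O)n (5 equiv), THF, reflux
Reagents that add atoms: paraformaldehyde (as formaldehyde), C=O
Why: Casnati–Skattebøl ortho-formylation: the magnesium phenoxide directs formaldehyde to the ortho carbon and the benzylic alkoxide is oxidised by a second formaldehyde through hydride transfer, the two ortho carbons being equivalent by symmetry so that one regioisomer should result.

**Step 11**
Reactants: 15 2,4-bis(allyloxy)-6-hydroxy-3-{[(1R)-2,6,6-trimethylcyclohex-2-en-1-yl]methyl}benzaldehyde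
Product: 16 3,5-bis(allyloxy)-2-(1-hydroxyethyl)-4-{[(1R)-2,6,6-trimethylcyclohex-2-en-1-yl]methyl}phenol (both carbinol epimers)
Conditions: MeMgBr (3 equiv), THF, –78 → 0 °C
Reagents that add atoms: methylmagnesium bromide, C[Mg]Br
Why: Grignard 1,2-addition to the aldehyde follows deprotonation of the phenol, and the configuration of the new carbinol carbon is irrelevant because it is oxidised in the next step.

**Step 12**
Reactants: 16 3,5-bis(allyloxy)-2-(1-hydroxyethyl)-4-{[(1R)-2,6,6-trimethylcyclohex-2-en-1-yl]methyl}phenol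
Product: 17 1-(2,4-bis(allyloxy)-6-hydroxy-3-{[(1R)-2,6,6-trimethylcyclohex-2-en-1-yl]methyl}phenyl)ethan-1-one
Conditions: MnO2 (activated, 15 equiv), CH2Cl2, rt
Reagents that add atoms: none
Why: Chemoselective MnO2 oxidation of the benzylic secondary alcohol should give the hydrogen-bonded ortho-hydroxyacetophenone without touching the isolated alkenes.

**Step 13**
Reactants: 17 1-(2,4-bis(allyloxy)-6-hydroxy-3-{[(1R)-2,6,6-trimethylcyclohex-2-en-1-yl]methyl}phenyl)ethan-1-one; 18 4-(allyloxy)benzaldehyde
Product: 20 (2E)-1-(2,4-bis(allyloxy)-6-hydroxy-3-{[(1R)-2,6,6-trimethylcyclohex-2-en-1-yl]methyl}phenyl)-3-[4-(allyloxy)phenyl]prop-2-en-1-one, via aldol adduct 19 (not isolated)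
Conditions: KOH (50% aq., 15 equiv), EtOH, 0 °C → rt
Reagents that add atoms: none
Why: Claisen–Schmidt condensation, a crossed aldol addition of the methyl ketone enolate to the non-enolisable aldehyde followed by E1cB dehydration, should give the E-chalcone.

**Step 14**
Reactants: 20 (2E)-1-(2,4-bis(allyloxy)-6-hydroxy-3-{[(1R)-2,6,6-trimethylcyclohex-2-en-1-yl]methyl}phenyl)-3-[4-(allyloxy)phenyl]prop-2-en-1-one
Product: 22 5,7-bis(allyloxy)-2-[4-(allyloxy)phenyl]-3-hydroxy-6-{[(1R)-2,6,6-trimethylcyclohex-2-en-1-yl]methyl}-4H-chromen-4-one, via dihydroflavonol 21 (not isolated)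
Conditions: H2O2 (30% aq., 6 equiv), NaOH (2 M aq., 6 equiv), MeOH/THF, 0 °C → rt
Reagents that add atoms: hydrogen peroxide, OO
Why: Algar–Flynn–Oyamada reaction: the phenoxide adds to the enone β-carbon while the enolate is hydroxylated by peroxide to the dihydroflavonol, which is dehydrogenated in the same medium, and alkaline peroxide does not epoxidise the unactivated ring alkene or the allyl ethers.

**Step 15**
Reactants: 22 5,7-bis(allyloxy)-2-[4-(allyloxy)phenyl]-3-hydroxy-6-{[(1R)-2,6,6-trimethylcyclohex-2-en-1-yl]methyl}-4H-chromen-4-one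
Product: 23 Ugonin G, 3,5,7-trihydroxy-2-(4-hydroxyphenyl)-6-{[(1R)-2,6,6-trimethylcyclohex-2-en-1-yl]methyl}-4H-chromen-4-one
Conditions: Pd(PPh3)4 (10 mol%), morpholine (10 equiv), THF, rt, argon
Reagents that add atoms: none
Why: Tsuji–Trost deallylation: zerovalent palladium ionises each aryl allyl ether to a π-allyl complex that morpholine captures, under neutral conditions that cannot add the C5 or C7 hydroxyl to the C2'=C3' alkene and that leave C1' untouched.

**Compound list**

1 | phloroglucinol | Oc1cc(O)cc(O)c1 | starting material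
2 | 5-[(triisopropylsilyl)oxy]benzene-1,3-diol | CC(C)[Si](Oc1cc(O)cc(O)c1)(C(C)C)C(C)C | intermediate
3 | [3,5-bis(methoxymethoxy)phenoxy]triisopropylsilane | COCOc1cc(OCOC)cc(O[Si](C(C)C)(C(C)C)C(C)C)c1 | intermediate
4 | geranyl bromide | CC(C)=CCC/C(C)=C/CBr | starting material
5 | [2,6-bis(methoxymethoxy)-4-(triisopropylsilyloxy)phenyl]lithium | [Li]c1c(OCOC)cc(O[Si](C(C)C)(C(C)C)C(C)C)cc1OCOC | intermediate
6 | [2,6-bis(methoxymethoxy)-4-(triisopropylsilyloxy)phenyl]copper (monovalent copper) | [Cu]c1c(OCOC)cc(O[Si](C(C)C)(C(C)C)C(C)C)cc1OCOC | intermediate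
7 | {4-[(2E)-3,7-dimethylocta-2,6-dien-1-yl]-3,5-bis(methoxymethoxy)phenoxy}triisopropylsilane | CC(C)=CCC/C(C)=C/Cc1c(OCOC)cc(O[Si](C(C)C)(C(C)C)C(C)C)cc1OCOC | intermediate
8 | 2-[(2E)-3,7-dimethylocta-2,6-dien-1-yl]-5-(triisopropylsilyloxy)benzene-1,3-diol | CC(C)=CCC/C(C)=C/Cc1c(O)cc(O[Si](C(C)C)(C(C)C)C(C)C)cc1O | intermediate
9 | 2-[(2E)-3,7-dimethylocta-2,6-dien-1-yl]-5-(triisopropylsilyloxy)-1,3-phenylene bis(2,2-dimethylpropanoate) | CC(C)=CCC/C(C)=C/Cc1c(OC(=O)C(C)(C)C)cc(O[Si](C(C)C)(C(C)C)C(C)C)cc1OC(=O)C(C)(C)C | intermediate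
10 | 2-{[(1R)-2,6,6-trimethylcyclohex-2-en-1-yl]methyl}-5-(triisopropylsilyloxy)-1,3-phenylene bis(2,2-dimethylpropanoate) | CC1=CCCC(C)(C)[C@H]1Cc1c(OC(=O)C(C)(C)C)cc(O[Si](C(C)C)(C(C)C)C(C)C)cc1OC(=O)C(C)(C)C | intermediate
11 | 2-{[(1R)-2,6,6-trimethylcyclohex-2-en-1-yl]methyl}-5-(triisopropylsilyloxy)benzene-1,3-diol | CC1=CCCC(C)(C)[C@H]1Cc1c(O)cc(O[Si](C(C)C)(C(C)C)C(C)C)cc1O | intermediate
12 | {3,5-bis(allyloxy)-4-{[(1R)-2,6,6-trimethylcyclohex-2-en-1-yl]methyl}phenoxy}triisopropylsilane | CC1=CCCC(C)(C)[C@H]1Cc1c(OCC=C)cc(O[Si](C(C)C)(C(C)C)C(C)C)cc1OCC=C | intermediate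
13 | 3,5-bis(allyloxy)-4-{[(1R)-2,6,6-trimethylcyclohex-2-en-1-yl]methyl}phenol | CC1=CCCC(C)(C)[C@H]1Cc1c(OCC=C)cc(O)cc1OCC=C | intermediate
14 | 3,5-bis(allyloxy)-2-(hydroxymethyl)-4-{[(1R)-2,6,6-trimethylcyclohex-2-en-1-yl]methyl}phenol (present as its magnesium salt) | CC1=CCCC(C)(C)[C@H]1Cc1c(OCC=C)cc(O)c(CO)c1OCC=C | intermediate
15 | 2,4-bis(allyloxy)-6-hydroxy-3-{[(1R)-2,6,6-trimethylcyclohex-2-en-1-yl]methyl}benzaldehyde | CC1=CCCC(C)(C)[C@H]1Cc1c(OCC=C)cc(O)c(C=O)c1OCC=C | intermediate
16 | 3,5-bis(allyloxy)-2-(1-hydroxyethyl)-4-{[(1R)-2,6,6-trimethylcyclohex-2-en-1-yl]methyl}phenol (both carbinol epimers) | CC1=CCCC(C)(C)[C@H]1Cc1c(OCC=C)cc(O)c(C(C)O)c1OCC=C | intermediate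
17 | 1-(2,4-bis(allyloxy)-6-hydroxy-3-{[(1R)-2,6,6-trimethylcyclohex-2-en-1-yl]methyl}phenyl)ethan-1-one | CC1=CCCC(C)(C)[C@H]1Cc1c(OCC=C)cc(O)c(C(C)=O)c1OCC=C | intermediate
18 | 4-(allyloxy)benzaldehyde | C=CCOc1ccc(C=O)cc1 | starting material
19 | 1-(2,4-bis(allyloxy)-6-hydroxy-3-{[(1R)-2,6,6-trimethylcyclohex-2-en-1-yl]methyl}phenyl)-3-[4-(allyloxy)phenyl]-3-hydroxypropan-1-one (both carbinol epimers) | CC1=CCCC(C)(C)[C@H]1Cc1c(OCC=C)cc(O)c(C(=O)CC(O)c2ccc(OCC=C)cc2)c1OCC=C | intermediate
20 | (2E)-1-(2,4-bis(allyloxy)-6-hydroxy-3-{[(1R)-2,6,6-trimethylcyclohex-2-en-1-yl]methyl}phenyl)-3-[4-(allyloxy)phenyl]prop-2-en-1-one | CC1=CCCC(C)(C)[C@H]1Cc1c(OCC=C)cc(O)c(C(=O)/C=C/c2ccc(OCC=C)cc2)c1OCC=C | intermediate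
21 | trans-5,7-bis(allyloxy)-2-[4-(allyloxy)phenyl]-3-hydroxy-6-{[(1R)-2,6,6-trimethylcyclohex-2-en-1-yl]methyl}chroman-4-one (both trans antipodes at C2/C3) | CC1=CCCC(C)(C)[C@H]1Cc1c(OCC=C)cc2OC(c3ccc(OCC=C)cc3)C(O)C(=O)c2c1OCC=C | intermediate
22 | 5,7-bis(allyloxy)-2-[4-(allyloxy)phenyl]-3-hydroxy-6-{[(1R)-2,6,6-trimethylcyclohex-2-en-1-yl]methyl}-4H-chromen-4-one | CC1=CCCC(C)(C)[C@H]1Cc1c(OCC=C)cc2oc(-c3ccc(OCC=C)cc3)c(O)c(=O)c2c1OCC=C | intermediate
23 | Ugonin G, 3,5,7-trihydroxy-2-(4-hydroxyphenyl)-6-{[(1R)-2,6,6-trimethylcyclohex-2-en-1-yl]methyl}-4H-chromen-4-one | CC1=CCCC(C)(C)[C@H]1Cc1c(O)cc2oc(-c3ccc(O)cc3)c(O)c(=O)c2c1O | target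

**Step count and risks**

Total step count: 15. Longest linear sequence: 15 steps (1 → 23); 4 and 18 enter as purchased fragments.

Steps most likely to fail:

1. Step 6. The chiral acid may discriminate the two faces of the terminal alkene poorly, because the substrate offers no nucleophile close to the reacting alkenes. Proton loss from the C2' cation may also spread to the methyl group (exocyclic alkene) or to C1' (tetrasubstituted alkene, which erases the stereocentre). The fallback is convergent and fixes the alkene position before the ring is attached. It sets out from 3 and comes back at 11. Aryllithium 5, generated from 3 as in step 3, would be added at –78 °C in THF to commercial racemic α-cyclocitral (2,6,6-trimethylcyclohex-2-ene-1-carbaldehyde) to give benzylic carbinol F1. Birch-type benzylic hydrogenolysis (Li, liquid NH3/THF, –78 °C, then NH4Cl) would remove the hydroxyl and give racemic bis-MOM arene F2. Acetal methanolysis as in step 4 would give racemic diol F3. Preparative HPLC on a polysaccharide chiral stationary phase would then separate the enantiomers, the (R)-enantiomer being 11, from which step 8 continues.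

2. Step 14. The phenoxide may close onto the α-carbon instead of the β-carbon (five-membered aurone pathway), a course favoured when the oxygen substituent ortho to the carbonyl twists the enone out of plane; the electron-rich chalcone may also be degraded oxidatively. The fallback closes ring C on an ynone, where only the six-membered mode is open, and introduces the C3 oxygen afterwards. It sets out from 15 and comes back at 22. Aldehyde 18 would be homologated with the Ohira–Bestmann reagent (K2CO3, MeOH) to 1-(allyloxy)-4-ethynylbenzene F4. Its lithium acetylide (n-BuLi, THF, –78 °C, 3 equiv) would be added to 15 to give propargylic alcohol F5, and MnO2 oxidation would give ynone F6. Et2NH in EtOH would close the ring by conjugate addition–elimination to flavone F7. C3 lithiation (LiN(i-Pr)2, THF, –78 °C), borylation with B(OMe)3 and oxidation with H2O2/NaOH would then give 22.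

3. Step 4. Acid meets a geranyl chain while two ortho phenols are being uncovered, so protonation of the C2=C3 or terminal alkene with capture by the neighbouring phenol oxygen (chroman formation) or by methanol may compete with acetal cleavage. The fallback avoids the acetal stage altogether (no new compound, F0). It sets out from 2 and comes back at 8. Silyl ether 2 would be C-geranylated directly at the carbon between its two hydroxyls with geraniol on acidic Al2O3 (1,2-dichloroethane, reflux; surface-templated ortho-allylation of phenols), the TIPS group shielding the other two ring carbons. This would give 8 without passing through 3, 5, 6 or 7, and step 5 follows.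

**Further compounds**

F1 | step 6 | [2,6-bis(methoxymethoxy)-4-(triisopropylsilyloxy)phenyl](2,6,6-trimethylcyclohex-2-en-1-yl)methanol (racemic, both diastereomers) | CC1=CCCC(C)(C)C1C(O)c1c(OCOC)cc(O[Si](C(C)C)(C(C)C)C(C)C)cc1OCOC
F2 | step 6 | racemic {3,5-bis(methoxymethoxy)-4-[(2,6,6-trimethylcyclohex-2-en-1-yl)methyl]phenoxy}triisopropylsilane | CC1=CCCC(C)(C)C1Cc1c(OCOC)cc(O[Si](C(C)C)(C(C)C)C(C)C)cc1OCOC
F3 | step 6 | racemic 2-[(2,6,6-trimethylcyclohex-2-en-1-yl)methyl]-5-(triisopropylsilyloxy)benzene-1,3-diol | CC1=CCCC(C)(C)C1Cc1c(O)cc(O[Si](C(C)C)(C(C)C)C(C)C)cc1O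
F4 | step 14 | 1-(allyloxy)-4-ethynylbenzene | C#Cc1ccc(OCC=C)cc1
F5 | step 14 | 3,5-bis(allyloxy)-2-{3-[4-(allyloxy)phenyl]-1-hydroxyprop-2-yn-1-yl}-4-{[(1R)-2,6,6-trimethylcyclohex-2-en-1-yl]methyl}phenol (both carbinol epimers) | CC1=CCCC(C)(C)[C@H]1Cc1c(OCC=C)cc(O)c(C(O)C#Cc2ccc(OCC=C)cc2)c1OCC=C
F6 | step 14 | 1-(2,4-bis(allyloxy)-6-hydroxy-3-{[(1R)-2,6,6-trimethylcyclohex-2-en-1-yl]methyl}phenyl)-3-[4-(allyloxy)phenyl]prop-2-yn-1-one | CC1=CCCC(C)(C)[C@H]1Cc1c(OCC=C)cc(O)c(C(=O)C#Cc2ccc(OCC=C)cc2)c1OCC=C
F7 | step 14 | 5,7-bis(allyloxy)-2-[4-(allyloxy)phenyl]-6-{[(1R)-2,6,6-trimethylcyclohex-2-en-1-yl]methyl}-4H-chromen-4-one | CC1=CCCC(C)(C)[C@H]1Cc1c(OCC=C)cc2oc(-c3ccc(OCC=C)cc3)cc(=O)c2c1OCC=C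
F0 | step 4 | none | none
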